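## Retrosynthetic overview
1. C10–C11: chelation-controlled addition of a non-8-enyl Grignard reagent to a tetrahydrofuran-2-carbaldehyde that already carries the C7 laurate. This sets C10, and the two oxygens never need to be told apart.
2. The aldehyde comes from ozonolysis of a styryl group. The laurate comes from acylating the only free OH present at that stage.
3. The only ring (the tetrahydrofuran, O–C6 bond) is closed by 5-exo SN2 attack of C9–OH on a C6 chloride with inversion. This fixes C6.
4. The chlorodiol comes from a 1,3-syn reduction (sets C9) of the 1,2-anti aldol adduct (sets C7) of the benzalacetone lithium enolate and (R)-2-chloroheptanal.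
5. (R)-2-Chloroheptanal comes from heptanal by organocatalytic α-chlorination, the only external source of chirality.

Assumption: positions are numbered C1–C19 as in 6,9-epoxynonadec-18-ene-7,10-diol (pentyl = C1–C5, ring carbons = C6–C9, carbinol = C10). The SMILES reads (6S,7S,9R,10R): ring 2,3-cis and 2,5-trans, C9/C10 threo. All named reagents and catalysts are taken as commercial.

## Route

Step 1
Reactants: 1 heptanal
Product: 2 (2R)-2-chloroheptanal
Conditions: (5R)-5-benzyl-2,2,3-trimethylimidazolidin-4-one·TFA (5 mol %), 2,3,4,5,6,6-hexachlorocyclohexa-2,4-dien-1-one (1.2 equiv), acetone, −30 °C; pentane/SiO2 filtration, used at once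
Reagents that add atoms: 2,3,4,5,6,6-hexachlorocyclohexa-2,4-dien-1-one, O=C1C(Cl)=C(Cl)C(Cl)=C(Cl)C1(Cl)Cl
Why: Enamine-catalysed asymmetric α-chlorination (MacMillan type), in which the (5R)-imidazolidinone forms the E-enamine turned away from its gem-dimethyl carbon, the benzyl group covers the Si face, and Cl+ from the dienone (driven by aromatisation to the phenol) enters on the open Re face to set C6 as (R) in about 92% ee.

Step 2
Reactants: 2 (2R)-2-chloroheptanal; 3 (E)-4-phenylbut-3-en-2-one
Product: 5 (1E,5S,6R)-6-chloro-5-hydroxy-1-phenylundec-1-en-3-one, via lithium dienolate 4 (not isolated)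
Conditions: 3, LDA (commercial solution), THF, −78 °C; then 2, −78 °C, 20 min; sat. aq NH4Cl at −78 °C
Reagents that add atoms: none
Why: Kinetic lithium aldol addition under Cornforth control, in which the C–Cl dipole lies anti to C=O and the methyl-ketone enolate passes H rather than pentyl, setting C7 as (S) (the 1,2-anti chlorohydrin, about 10:1 expected, minor isomer removed on silica), while the short time at −78 °C prevents racemisation of 2, epoxide closure and oxa-Michael closure.

Step 3
Reactants: 5 (1E,5S,6R)-6-chloro-5-hydroxy-1-phenylundec-1-en-3-one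
Product: 7 (1E,3R,5S,6R)-6-chloro-1-phenylundec-1-ene-3,5-diol, via diethylboron chelate 6 (not isolated)
Conditions: Et2BOMe, THF/MeOH 4:1, −78 °C; NaBH4, −78 °C; then evaporation from MeOH (×3)
Reagents that add atoms: none
Why: Narasaka–Prasad 1,3-syn reduction, in which boron ties the C7 alkoxide and the ketone into a six-membered half-chair chelate and external hydride adds axially in 1,2-fashion to give the 7,9-syn diol with C9 as (R), the secondary chloride and the styrene being inert to NaBH4 at −78 °C.

Step 4
Reactants: 7 (1E,3R,5S,6R)-6-chloro-1-phenylundec-1-ene-3,5-diol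
Product: 8 (2S,3S,5R)-2-pentyl-5-[(E)-2-phenylethenyl]oxolan-3-ol
Conditions: AgOTf, Ag2O, THF, rt, dark
Reagents that add atoms: none
Why: Silver(I)-assisted intramolecular Williamson-type etherification (5-exo-tet SN2), in which Ag+ pulls on chloride while C9–OH attacks C6 from the back, inverting C6 from (R)-Cl to (S)-O with C7 and C9 untouched to give the 2,3-cis-2,5-trans ring, while Ag2O buffers the acid so that neither base-induced epoxide formation nor acid-induced allylic ionisation competes.

Step 5
Reactants: 8 (2S,3S,5R)-2-pentyl-5-[(E)-2-phenylethenyl]oxolan-3-ol; 9 dodecanoyl chloride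
Product: 10 (2S,3S,5R)-2-pentyl-5-[(E)-2-phenylethenyl]oxolan-3-yl dodecanoate
Conditions: Et3N, DMAP (cat.), CH2Cl2, 0 °C to rt
Reagents that add atoms: none
Why: DMAP-catalysed O-acylation with an acid chloride works cleanly because 8 has a single hydroxyl group, so the laurate goes onto C7–O before the C10 oxygen exists, no protecting group is needed and no stereocentre is touched.

Step 6
Reactants: 10 (2S,3S,5R)-2-pentyl-5-[(E)-2-phenylethenyl]oxolan-3-yl dodecanoate
Product: 12 (2S,3S,5R)-5-formyl-2-pentyloxolan-3-yl dodecanoate, via secondary ozonide 11 (not isolated)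
Conditions: O3, CH2Cl2, −78 °C; then Me2S, −78 °C to rt; quick SiO2 filtration (removes PhCHO), used at once
Reagents that add atoms: ozone, [O-][O+]=O
Why: Ozonolysis (Criegee mechanism) with reductive work-up cleaves the styryl C=C as the only reactive π bond, the ester and ring ether survive at −78 °C, the neutral Me2S reduction avoids epimerising the α-alkoxy aldehyde at C9, and the terminal alkene of the target is not yet present.

Step 7
Reactants: 12 (2S,3S,5R)-5-formyl-2-pentyloxolan-3-yl dodecanoate; 13 9-bromonon-1-ene
Product: 15 (2S,3S,5R)-5-[(1R)-1-hydroxydec-9-en-1-yl]-2-pentyloxolan-3-yl dodecanoate, via Grignard reagent 14 (not isolated)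
Conditions: 13, Mg, Et2O, reflux; 12, MgBr2·OEt2 (2 equiv), CH2Cl2, −78 °C, then 14 (1.2 equiv), −78 °C; sat. aq NH4Cl
Reagents that add atoms: none
Why: Cram-chelate-controlled Grignard addition, in which MgBr2 in non-coordinating CH2Cl2 locks the ring oxygen and the aldehyde oxygen in a five-membered chelate so that the alkyl group enters the Re face (flanked by C9–H rather than ring C8) to give the threo (10R) carbinol, and at −78 °C the chelate-activated aldehyde reacts far faster than the secondary laurate.

## Compound list
1 | heptanal | CCCCCCC=O | starting material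
2 | (2R)-2-chloroheptanal | O=C[C@@H](CCCCC)Cl | intermediate
3 | (E)-4-phenylbut-3-en-2-one (benzalacetone) | CC(=O)/C=C/c1ccccc1 | starting material
4 | lithium (3E)-4-phenylbuta-1,3-dien-2-olate | C=C(O[Li])/C=C/c1ccccc1 | intermediate
5 | (1E,5S,6R)-6-chloro-5-hydroxy-1-phenylundec-1-en-3-one | O=C(/C=C/c1ccccc1)C[C@H](O)[C@@H](CCCCC)Cl | intermediate
6 | O-diethylboryl chelate of 5 | O=C(/C=C/c1ccccc1)C[C@H](OB(CC)CC)[C@@H](CCCCC)Cl | intermediate
7 | (1E,3R,5S,6R)-6-chloro-1-phenylundec-1-ene-3,5-diol | c1ccccc1/C=C/[C@H](O)C[C@H](O)[C@@H](CCCCC)Cl | intermediate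
8 | (2S,3S,5R)-2-pentyl-5-[(E)-2-phenylethenyl]oxolan-3-ol | c1ccccc1/C=C/[C@H]2C[C@H](O)[C@H](CCCCC)O2 | intermediate
9 | dodecanoyl (lauroyl) chloride | CCCCCCCCCCCC(=O)Cl | starting material
10 | (2S,3S,5R)-2-pentyl-5-[(E)-2-phenylethenyl]oxolan-3-yl dodecanoate | c1ccccc1/C=C/[C@H]2C[C@H](OC(=O)CCCCCCCCCCC)[C@H](CCCCC)O2 | intermediate
11 | (2S,3S,5R)-2-pentyl-5-(5-phenyl-1,2,4-trioxolan-3-yl)oxolan-3-yl dodecanoate (trioxolane carbons undefined) | c1ccccc1C2OOC(O2)[C@H]3C[C@H](OC(=O)CCCCCCCCCCC)[C@H](CCCCC)O3 | intermediate
12 | (2S,3S,5R)-5-formyl-2-pentyloxolan-3-yl dodecanoate | O=C[C@H]1C[C@H](OC(=O)CCCCCCCCCCC)[C@H](CCCCC)O1 | intermediate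
13 | 9-bromonon-1-ene | C=CCCCCCCCBr | starting material
14 | non-8-en-1-ylmagnesium bromide | C=CCCCCCCC[Mg]Br | intermediate
15 | (2S,3S,5R)-5-[(1R)-1-hydroxydec-9-en-1-yl]-2-pentyloxolan-3-yl dodecanoate (CNP0124067.1) | C=CCCCCCCC[C@@H](O)[C@H]1C[C@H](OC(=O)CCCCCCCCCCC)[C@H](CCCCC)O1 | target

## Step count and risks
Total step count: 7. Longest linear sequence: 7 (1 → 2 → 5 → 7 → 8 → 10 → 12 → 15).

Origin of the stereocentres:
- C6: set in step 1 and inverted in step 4.
- C7: set in step 2.
- C9: set in step 3.
- C10: set in step 7.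

**Step 7 is the most exposed.** Incomplete chelation would give the (10S) epimer, and surplus Grignard reagent could attack the laurate. Acyl migration from O7 to O10 is not a concern, because the two groups sit on opposite ring faces. The fallback sets out from 14, with 12 as partner, and comes back at 15. It replaces substrate control with a basic Grignard reagent by catalyst control with a non-basic organozinc. Compound 14 is transmetalated with ZnCl2 (0.5 equiv, Et2O), and the magnesium halide is precipitated with dioxane. This gives salt-free di(non-8-en-1-yl)zinc F1. F1 is added to 12 with Ti(OiPr)4 and (4S,5S)-TADDOL (20 mol %) in toluene at −25 °C. The (S,S)-titanium TADDOLate directs the alkyl group to the Re face of the aldehyde, the face that gives (10R). A dialkylzinc leaves the ester alone.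

**Step 4 comes second.** The C9 carbinol of 7 and the C9 ether of 8 are cinnamyl-type, so Ag(I) or adventitious acid could ionise them and scramble C9. A semipinacol shift of the chlorohydrin is also conceivable. The fallback sets out from 2 and comes back at 12. It carries the future aldehyde as an acetal instead of a styrene.
- Commercial 1,1-dimethoxypropan-2-one is deprotonated with LDA to lithium 3,3-dimethoxyprop-1-en-2-olate F2.
- F2 adds to 2 under the same Cornforth control to give (4S,5R)-5-chloro-4-hydroxy-1,1-dimethoxydecan-2-one F3.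
- Narasaka–Prasad reduction, through the diethylboron chelate F4, gives (2R,4S,5R)-5-chloro-1,1-dimethoxydecane-2,4-diol F5.
- The carbinol of F5 is flanked by an acetal and cannot ionise. The ring is therefore closed with AgOTf/Ag2O, or by heating in water, to (2S,3S,5R)-5-(dimethoxymethyl)-2-pentyloxolan-3-ol F6.
- Acylation with 9 gives (2S,3S,5R)-5-(dimethoxymethyl)-2-pentyloxolan-3-yl dodecanoate F7.
- Aqueous TFA in CH2Cl2 at 0 °C then unmasks 12, so no ozonolysis is needed.

**Step 2 comes third.** The basic enolate can racemise 2. The lithium aldolate can undergo retro-aldol, epoxide closure or oxa-Michael closure onto the enone, and the anti:syn ratio may be modest. The fallback sets out from 3 and comes back at 5. It replaces the basic metal enolate by a neutral, isolated nucleophile in a Lewis-acid aldol. Compound 3 is converted (TMSOTf, Et3N, CH2Cl2, 0 °C) into trimethyl{[(3E)-4-phenylbuta-1,3-dien-2-yl]oxy}silane F8. F8 is then added to 2 in a Mukaiyama aldol reaction with BF3·OEt2 in CH2Cl2 at −78 °C. The open transition state with a monodentate Lewis acid follows the polar Felkin–Anh/Cornforth sense and gives the same 1,2-anti adduct. No base is present, and aqueous work-up delivers 5.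

## Further compounds
F1 | step 7 | di(non-8-en-1-yl)zinc | C=CCCCCCCC[Zn]CCCCCCCC=C
F2 | step 4 | lithium 3,3-dimethoxyprop-1-en-2-olate | C=C(O[Li])C(OC)OC
F3 | step 4 | (4S,5R)-5-chloro-4-hydroxy-1,1-dimethoxydecan-2-one | COC(OC)C(=O)C[C@H](O)[C@@H](CCCCC)Cl
F4 | step 4 | O-diethylboryl chelate of F3 | COC(OC)C(=O)C[C@H](OB(CC)CC)[C@@H](CCCCC)Cl
F5 | step 4 | (2R,4S,5R)-5-chloro-1,1-dimethoxydecane-2,4-diol | COC(OC)[C@H](O)C[C@H](O)[C@@H](CCCCC)Cl
F6 | step 4 | (2S,3S,5R)-5-(dimethoxymethyl)-2-pentyloxolan-3-ol | COC(OC)[C@H]1C[C@H](O)[C@H](CCCCC)O1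
F7 | step 4 | (2S,3S,5R)-5-(dimethoxymethyl)-2-pentyloxolan-3-yl dodecanoate | COC(OC)[C@H]1C[C@H](OC(=O)CCCCCCCCCCC)[C@H](CCCCC)O1
F8 | step 2 | trimethyl{[(3E)-4-phenylbuta-1,3-dien-2-yl]oxy}silane | C=C(O[Si](C)(C)C)/C=C/c1ccccc1
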